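**Strategy.** The route rests on cutting ring C of the flavanone half at O1–C2 and C3–C4. Ring C is an oxygen heterocycle fused to phloroglucinol ring A; its trans-related C2/C3 carbons map onto an (E)-stilbene, and O1, C8a, C4a and C4 map onto an o-quinone methide of ring A. One acid-catalysed hetero-Diels–Alder reaction therefore forms both bonds, ring C and both stereocentres. The alkene partner is an (E)-8-(4-benzyloxystyryl)luteolin that already carries the sulfate at O7 as an electron-withdrawing trichloroethyl diester; the diene source is 3,5-bis(benzyloxy)-2-(hydroxymethyl)phenol. C4 is raised to the ketone afterwards.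

Key step: step 11

Assumption: the target is drawn as the free hydrogen sulfate; since aryl hydrogen sulfates hydrolyse easily, the sulfate is carried as a neutral trichloroethyl diester, released as its ammonium salt and protonated only in the last operation, and the catalyst enantiomer in step 11 is fixed by a pilot run.

Locants: unprimed and single-primed positions belong to the flavanone (flavan) unit, double-primed to the chromone of the luteolin unit, triple-primed to its catechol ring.

**Step 1**
Reactants: 1 4-(benzyloxy)benzaldehyde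
Product: 2 4-(benzyloxy)styrene
Conditions: Ph3PCH3Br, KOtBu, THF, 0 °C to rt
Reagents that add atoms: methyltriphenylphosphonium bromide, C[P+](c1ccccc1)(c1ccccc1)c1ccccc1.[Br-]
Why: Wittig methylenation of an unhindered, non-enolisable aryl aldehyde with the unstabilised ylide is reliable, and the benzyl ether is inert to it.

**Step 2**
Reactants: 3 luteolin
Product: 4 3',4'-O-(diphenylmethylene)luteolin
Conditions: Ph2CCl2, Ph2O, 175 °C
Reagents that add atoms: dichlorodiphenylmethane, ClC(Cl)(c1ccccc1)c1ccccc1
Why: Ketalisation by double substitution at the gem-dichloride can close a five-membered ring only on the 3',4'-catechol, so the meta-related 5- and 7-hydroxyls stay free.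

**Step 3**
Reactants: 4 3',4'-O-(diphenylmethylene)luteolin
Product: 5 7-O-methoxymethyl-3',4'-O-(diphenylmethylene)luteolin
Conditions: MOMCl (1.1 equiv), K2CO3, acetone, 0 °C to rt
Reagents that add atoms: chloromethyl methyl ether, COCCl
Why: Williamson-type O-alkylation takes the most acidic and accessible 7-hydroxyl, whereas the 5-hydroxyl is held in a hydrogen bond to the C4 carbonyl and should stay free under these mild conditions.

**Step 4**
Reactants: 5 7-O-methoxymethyl-3',4'-O-(diphenylmethylene)luteolin
Product: 6 5-O-benzyl-7-O-methoxymethyl-3',4'-O-(diphenylmethylene)luteolin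
Conditions: BnBr, K2CO3, n-Bu4NI (cat.), DMF, 70 °C
Reagents that add atoms: benzyl bromide, BrCc1ccccc1
Why: Williamson etherification under more forcing conditions breaks the chelate and benzylates O5, which is needed because an alkylated O5 steers the next iodination to C8 and not C6; the MOM ether and the ketal are inert to base.

**Step 5**
Reactants: 6 5-O-benzyl-7-O-methoxymethyl-3',4'-O-(diphenylmethylene)luteolin
Product: 7 8-iodo-5-O-benzyl-7-O-methoxymethyl-3',4'-O-(diphenylmethylene)luteolin
Conditions: NIS, TFA (10 mol%), MeCN, 0 °C to rt, dark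
Reagents that add atoms: N-iodosuccinimide, O=C1CCC(=O)N1I
Why: Electrophilic aromatic iodination of a 5,7-di-O-alkylated flavone prefers C8 (ortho to O7 and O1, para to O5), and the ketal-bearing ring is deactivated by conjugation with the pyranone.

**Step 6**
Reactants: 7 8-iodo-5-O-benzyl-7-O-methoxymethyl-3',4'-O-(diphenylmethylene)luteolin; 2 4-(benzyloxy)styrene
Product: 8 (E)-8-[2-(4-benzyloxyphenyl)ethenyl]-5-O-benzyl-7-O-methoxymethyl-3',4'-O-(diphenylmethylene)luteolin
Conditions: Pd(OAc)2 (10 mol%), P(o-tol)3, NaOAc, n-Bu4NBr, DMF, 100 °C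
Reagents that add atoms: none
Why: Mizoroki–Heck reaction: the aryl iodide adds to zerovalent palladium, the styrene inserts with the aryl group going to its terminal carbon, and syn β-hydride elimination gives the (E)-stilbene; the small oxygen substituents flanking C8 should be tolerated at this temperature.

**Step 7**
Reactants: 8 (E)-8-[2-(4-benzyloxyphenyl)ethenyl]-5-O-benzyl-7-O-methoxymethyl-3',4'-O-(diphenylmethylene)luteolin
Product: 9 (E)-8-[2-(4-benzyloxyphenyl)ethenyl]-5-O-benzyl-3',4'-O-(diphenylmethylene)luteolin (free 7-OH)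
Conditions: HCl (0.5 M) in MeOH/THF (1:1), 40 °C
Reagents that add atoms: none
Why: Acid-catalysed acetal exchange with methanol removes the MOM group; benzyl ethers are untouched, and the diphenylmethylene ketal (which needs hot aqueous acid) and the stilbene should survive the dilute acid.

**Step 8**
Reactants: 9 (E)-8-[2-(4-benzyloxyphenyl)ethenyl]-5-O-benzyl-3',4'-O-(diphenylmethylene)luteolin
Product: 10 (E)-5-(benzyloxy)-8-[2-(4-benzyloxyphenyl)ethenyl]-2-(2,2-diphenyl-1,3-benzodioxol-5-yl)-4-oxo-4H-chromen-7-yl 2,2,2-trichloroethyl sulfate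
Conditions: Cl3CCH2OSO2Cl, Et3N, DMAP (20 mol%), THF, 0 °C to rt
Reagents that add atoms: 2,2,2-trichloroethyl chlorosulfate, ClS(=O)(=O)OCC(Cl)(Cl)Cl
Why: O-Sulfonylation of the single free phenol with the chlorosulfate under DMAP catalysis installs the sulfate as a neutral trichloroethyl diester, which is stable to acid and oxidants and makes the chromone ring the electron-poor end of the stilbene.

**Step 9**
Reactants: 11 2,4,6-trihydroxybenzaldehyde
Product: 12 2,4-bis(benzyloxy)-6-hydroxybenzaldehyde
Conditions: BnBr (2.05 equiv), K2CO3, DMF, 0 °C to rt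
Reagents that add atoms: benzyl bromide, BrCc1ccccc1
Why: Williamson etherification alkylates the 4-hydroxyl and one ortho hydroxyl, after which the remaining ortho hydroxyl is chelated to the aldehyde and should resist a third benzylation at this stoichiometry.

**Step 10**
Reactants: 12 2,4-bis(benzyloxy)-6-hydroxybenzaldehyde
Product: 13 3,5-bis(benzyloxy)-2-(hydroxymethyl)phenol
Conditions: NaBH4, THF/MeOH, 0 °C; neutral work-up, used at once
Reagents that add atoms: none
Why: Borohydride reduction of the aldehyde gives the o-hydroxybenzyl alcohol, which is acid-sensitive and is therefore worked up without acid and used directly.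

**Step 11**
Reactants: 13 3,5-bis(benzyloxy)-2-(hydroxymethyl)phenol; 10 (E)-stilbene trichloroethyl sulfate
Product: 15 (2R,3S)-2,3-trans flavan–flavone cycloadduct (C4 = CH2; C3 bonded to C8''), via o-quinone methide 14 (not isolated)
Conditions: (R)-3,3'-bis(2,4,6-triisopropylphenyl)-1,1'-binaphthyl-2,2'-diyl hydrogen phosphate (10 mol%), 3 Å molecular sieves, CH2Cl2, −20 °C to rt, slow addition of 13 (2.5 equiv)
Reagents that add atoms: none
Why: Proposed new method: the phosphoric acid dehydrates 13 to o-quinone methide 14 and stays hydrogen-bonded to its oxygen as a chiral contact ion pair; the alkene carbon next to the chromone (future C3) attacks the methide carbon (future C4) while charge builds at the carbon bearing the 4-benzyloxyphenyl ring (future C2), which the phenolic oxygen then captures, so the event is an asynchronous inverse-demand hetero-Diels–Alder reaction whose closest known relatives are chiral-phosphoric-acid-catalysed [4+2] cycloadditions of o-quinone methides from o-hydroxybenzyl alcohols with styrenes and other electron-rich alkenes, not yet shown for a hindered stilbene in enantioselective form. Ring C, the only ring closed, forms by the cycloaddition itself (if the path turns stepwise, by six-membered capture of the benzylic cation by O1). The C2/C3 trans relation follows from suprafacial addition to the (E)-alkene and is also the diequatorial outcome that a stepwise closure would favour; the absolute configuration (2R,3S) is set by the catalyst, whose triisopropylphenyl walls should leave one alkene face open to the bound methide. The step needs regioselectivity (O1 to the carbon bearing the 4-benzyloxyphenyl ring), which the push–pull alkene secures: the para-benzyloxy group stabilises charge at C2, whereas the chromone ring is twisted and made electron-poor by the sulfate diester at O7''. Slow addition of 13 should suppress self-condensation of the electron-rich methide.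

**Step 12**
Reactants: 15 (2R,3S)-flavan–flavone cycloadduct
Product: 16 (2R,3R)-4-hydroxyflavan–flavone (mixture of C4 epimers)
Conditions: DDQ (1.5 equiv), CH2Cl2/H2O (18:1), 0 °C to rt
Reagents that add atoms: water, O
Why: DDQ benzylic oxidation: hydride abstraction at C4 gives a cation stabilised by O1, O5 and O7 of ring A (far better than a cation at C2 with one para oxygen) and water captures it, as known for O-benzylated flavans; benzyl ethers, ketal and sulfate diester should not be attacked at this temperature.

**Step 13**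
Reactants: 16 (2R,3R)-4-hydroxyflavan–flavone
Product: 17 (2R,3S)-protected flavanone–flavone (C4 ketone)
Conditions: Dess–Martin periodinane, NaHCO3, CH2Cl2, 0 °C to rt
Reagents that add atoms: none
Why: Dess–Martin oxidation of the secondary benzylic alcohol under buffered, non-basic conditions gives the C4 ketone without disturbing the enolisable C3 centre, and both C4 epimers converge.

**Step 14**
Reactants: 17 (2R,3S)-protected flavanone–flavone
Product: 19 CNP0314990.1 (free hydrogen sulfate), via ammonium salt 18 (not isolated)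
Conditions: H2 (1 atm), Pd/C (10% Pd), HCO2NH4 (5 equiv), THF/MeOH, rt; then HCl (1.0 equiv), 0 °C, C18 desalting
Reagents that add atoms: none
Why: Catalytic hydrogenolysis cleaves the four benzyl ethers and the diphenylmethylene ketal, while reduction of one C–Cl bond of the trichloroethyl group triggers β-elimination to the aryl sulfate anion (a known cleavage of this sulfate protecting group with Pd/C and ammonium formate); the near-neutral medium should leave C2 and C3 untouched, and the sulfate stays a salt until the cold protonation.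

**Compound list**

1 | 4-(benzyloxy)benzaldehyde | O=Cc1ccc(OCc2ccccc2)cc1 | starting material
2 | 4-(benzyloxy)styrene | C=Cc1ccc(OCc2ccccc2)cc1 | intermediate
3 | luteolin | O=c1cc(-c2ccc(O)c(O)c2)oc2cc(O)cc(O)c12 | starting material
4 | 3',4'-O-(diphenylmethylene)luteolin | O=c1cc(-c2ccc3OC(c4ccccc4)(c5ccccc5)Oc3c2)oc2cc(O)cc(O)c12 | intermediate
5 | 7-O-methoxymethyl-3',4'-O-(diphenylmethylene)luteolin | O=c1cc(-c2ccc3OC(c4ccccc4)(c5ccccc5)Oc3c2)oc2cc(OCOC)cc(O)c12 | intermediate
6 | 5-O-benzyl-7-O-methoxymethyl-3',4'-O-(diphenylmethylene)luteolin | O=c1cc(-c2ccc3OC(c4ccccc4)(c5ccccc5)Oc3c2)oc2cc(OCOC)cc(OCc6ccccc6)c12 | intermediate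
7 | 8-iodo-5-O-benzyl-7-O-methoxymethyl-3',4'-O-(diphenylmethylene)luteolin | O=c1cc(-c2ccc3OC(c4ccccc4)(c5ccccc5)Oc3c2)oc2c(I)c(OCOC)cc(OCc6ccccc6)c12 | intermediate
8 | (E)-8-[2-(4-benzyloxyphenyl)ethenyl]-5-O-benzyl-7-O-methoxymethyl-3',4'-O-(diphenylmethylene)luteolin | O=c1cc(-c2ccc3OC(c4ccccc4)(c5ccccc5)Oc3c2)oc2c(/C=C/c7ccc(OCc8ccccc8)cc7)c(OCOC)cc(OCc6ccccc6)c12 | intermediate
9 | (E)-8-[2-(4-benzyloxyphenyl)ethenyl]-5-O-benzyl-3',4'-O-(diphenylmethylene)luteolin | O=c1cc(-c2ccc3OC(c4ccccc4)(c5ccccc5)Oc3c2)oc2c(/C=C/c7ccc(OCc8ccccc8)cc7)c(O)cc(OCc6ccccc6)c12 | intermediate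
10 | (E)-5-(benzyloxy)-8-[2-(4-benzyloxyphenyl)ethenyl]-2-(2,2-diphenyl-1,3-benzodioxol-5-yl)-4-oxo-4H-chromen-7-yl 2,2,2-trichloroethyl sulfate | O=c1cc(-c2ccc3OC(c4ccccc4)(c5ccccc5)Oc3c2)oc2c(/C=C/c7ccc(OCc8ccccc8)cc7)c(OS(=O)(=O)OCC(Cl)(Cl)Cl)cc(OCc6ccccc6)c12 | intermediate
11 | 2,4,6-trihydroxybenzaldehyde | O=Cc1c(O)cc(O)cc1O | starting material
12 | 2,4-bis(benzyloxy)-6-hydroxybenzaldehyde | O=Cc1c(O)cc(OCc2ccccc2)cc1OCc1ccccc1 | intermediate
13 | 3,5-bis(benzyloxy)-2-(hydroxymethyl)phenol | OCc1c(O)cc(OCc2ccccc2)cc1OCc1ccccc1 | intermediate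
14 | 3,5-bis(benzyloxy)-6-methylidenecyclohexa-2,4-dien-1-one (o-quinone methide, not isolated) | C=C1C(OCc2ccccc2)=CC(OCc2ccccc2)=CC1=O | intermediate
15 | (2R,3S)-5,7-bis(benzyloxy)-2-(4-benzyloxyphenyl)chroman bonded at C3 to C8'' of the chromone unit of 10 (5''-O-benzyl, 3''',4'''-O-diphenylmethylene, 7''-O-trichloroethyl sulfate); H2 and H3 trans | C1c2c(OCc3ccccc3)cc(OCc3ccccc3)cc2O[C@@H](c2ccc(OCc3ccccc3)cc2)[C@@H]1c1c(OS(=O)(=O)OCC(Cl)(Cl)Cl)cc(OCc2ccccc2)c2c(=O)cc(-c3ccc4OC(c5ccccc5)(c6ccccc6)Oc4c3)oc12 | intermediate
16 | (2R,3R)-4-hydroxy derivative of 15 (C4 epimers; same spatial arrangement at C2 and C3) | OC1c2c(OCc3ccccc3)cc(OCc3ccccc3)cc2O[C@@H](c2ccc(OCc3ccccc3)cc2)[C@@H]1c1c(OS(=O)(=O)OCC(Cl)(Cl)Cl)cc(OCc2ccccc2)c2c(=O)cc(-c3ccc4OC(c5ccccc5)(c6ccccc6)Oc4c3)oc12 | intermediate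
17 | (2R,3S)-4-oxo derivative of 15 (protected flavanone–flavone) | O=C1c2c(OCc3ccccc3)cc(OCc3ccccc3)cc2O[C@@H](c2ccc(OCc3ccccc3)cc2)[C@@H]1c1c(OS(=O)(=O)OCC(Cl)(Cl)Cl)cc(OCc2ccccc2)c2c(=O)cc(-c3ccc4OC(c5ccccc5)(c6ccccc6)Oc4c3)oc12 | intermediate
18 | ammonium salt of the target sulfate (not isolated) | [NH4+].O=C1c2c(O)cc(O)cc2O[C@@H](c2ccc(O)cc2)[C@@H]1c1c(OS(=O)(=O)[O-])cc(O)c2c(=O)cc(-c3ccc(O)c(O)c3)oc12 | intermediate
19 | CNP0314990.1, (2R,3S)-5,7-dihydroxy-2-(4-hydroxyphenyl)-3-[2-(3,4-dihydroxyphenyl)-5-hydroxy-4-oxo-7-(sulfooxy)-4H-chromen-8-yl]chroman-4-one | O=C1c2c(O)cc(O)cc2O[C@@H](c2ccc(O)cc2)[C@@H]1c1c(OS(=O)(=O)O)cc(O)c2c(=O)cc(-c3ccc(O)c(O)c3)oc12 | target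

**Totals.** Total step count: 14. Longest linear sequence: 11 steps (luteolin 3 to 19 through steps 2–8 and 11–14).

**Steps most likely to fail**

1. Step 11 (proposed new method). What may go wrong: poor facial selectivity under the chiral acid, bond formation with the opposite regiochemistry, or self-condensation of the quinone methide before it meets the hindered alkene. Fallback (known chemistry): give up catalyst control of the absolute configuration. The fallback sets out from 10 and 13, which are heated together in toluene at 110 °C, or stirred with achiral diphenyl phosphate, in the known uncatalysed o-quinone methide Diels–Alder mode for styrenes and stilbenes. This should give the racemic trans adduct, that is 15 together with its (2S,3R) enantiomer F1. Preparative HPLC on an amylose tris(3,5-dimethylphenylcarbamate) phase then removes F1, and the route is rejoined at 15.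

2. Step 12. What may go wrong: loss of the C3 proton from the C4 cation (flav-3-ene formation, which erases C3), hydride abstraction at C2, or stalled conversion because the C3 aryl group shields C4. Fallback: replace quinone hydride abstraction by lead-mediated acetoxylation. The fallback sets out from 15, which is treated with Pb(OAc)4 in benzene at rt (known C4 acetoxylation of flavans with an oxygenated ring A) to give the 4-acetoxyflavan F2. Solvolysis of F2 in wet THF with a trace of pyridinium p-toluenesulfonate then gives 16, where the route is rejoined.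

3. Step 14. What may go wrong: incomplete fragmentation of the trichloroethyl group, slowing of the catalyst by chloride, partial hydrolysis of the sulfate, or over-reduction during the long concurrent hydrogenolysis. Fallback: stage the two cleavages with different chemistry. The fallback sets out from 17, which is treated with Zn dust and HCO2NH4 in MeOH/THF at rt; this reductive fragmentation removes only the trichloroethyl group and gives the fully O-protected aryl sulfate ammonium salt F3. Hydrogenolysis of F3 (H2, Pd(OH)2/C, THF/MeOH) then gives 18, which is protonated as in step 14.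

**Further compounds**

F1 | step 11 | (2S,3R) enantiomer of 15 | C1c2c(OCc3ccccc3)cc(OCc3ccccc3)cc2O[C@H](c2ccc(OCc3ccccc3)cc2)[C@H]1c1c(OS(=O)(=O)OCC(Cl)(Cl)Cl)cc(OCc2ccccc2)c2c(=O)cc(-c3ccc4OC(c5ccccc5)(c6ccccc6)Oc4c3)oc12
F2 | step 12 | 4-acetoxy derivative of 15 (C4 epimers; C2 and C3 as in 15) | CC(=O)OC1c2c(OCc3ccccc3)cc(OCc3ccccc3)cc2O[C@@H](c2ccc(OCc3ccccc3)cc2)[C@@H]1c1c(OS(=O)(=O)OCC(Cl)(Cl)Cl)cc(OCc2ccccc2)c2c(=O)cc(-c3ccc4OC(c5ccccc5)(c6ccccc6)Oc4c3)oc12
F3 | step 14 | ammonium salt of the 7''-O-sulfate of 17 with all benzyl ethers and the ketal intact | [NH4+].O=C1c2c(OCc3ccccc3)cc(OCc3ccccc3)cc2O[C@@H](c2ccc(OCc3ccccc3)cc2)[C@@H]1c1c(OS(=O)(=O)[O-])cc(OCc2ccccc2)c2c(=O)cc(-c3ccc4OC(c5ccccc5)(c6ccccc6)Oc4c3)oc12
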